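**Retrosynthetic overview** (isochromenone numbering O2, C1, C3–C8a; side chain C1'–C7')
1. Target ⇐ removal of four Et3Si ethers ⇐ intramolecular hetero-Diels–Alder reaction of a 1,3-diacylallene: O2=C3–C4=C4a (1-oxadiene) plus the C8a=C1 vinyl group closes the carbocycle (C4a–C8a) and the pyran (O2–C1) together and sets C8a.
2. Diacylallene ⇐ skipped ynedione ⇐ double oxidation of the diol made by acetylide addition (C5–C6 bond) of a side-chain homopropargylic alcohol to a C6 aldehyde.
3. C6 aldehyde (C1, C8a, C8, C7, C6) ⇐ diethyl D-tartrate: C8 bought, C7 by Fráter–Seebach C-methylation, one ester converted into the vinyl group.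
4. Side-chain alkyne (C5–C3, C1'–C7') ⇐ L-isoleucine (C4', C5' bought; C3' by Cram-chelate MeMgBr addition to an α-hydroxy ynone), 3,3-diethoxypropyne and propargyl bromide.
5. Ring order: no ring exists before the cycloaddition; both rings form in that one step.

Assumption: the carbinol carbons created in steps 12 and 13 are carried as epimer mixtures (both become ketones in step 14), so 19 and 20 are drawn without configuration there; the same holds for the aminal carbon of 16 and the allene axis of 22.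

**Route**

Step 1
Reactants: 1 diethyl D-tartrate
Product: 2 diethyl (2S,3S)-2-hydroxy-3-[(triethylsilyl)oxy]butanedioate
Conditions: Et3SiCl (1.0 equiv), imidazole, CH2Cl2, 0 °C
Reagents that add atoms: chlorotriethylsilane CC[Si](Cl)(CC)CC
Why: O-silylation with one equivalent of silyl chloride protects one hydroxyl of the C2-symmetric diol (either one gives the same compound), touches no stereocentre and leaves one hydroxyl for dianion formation.

Step 2
Reactants: 2 diethyl (2S,3S)-2-hydroxy-3-[(triethylsilyl)oxy]butanedioate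
Product: 4 diethyl (2S,3S)-2-methyl-2,3-bis[(triethylsilyl)oxy]butanedioate, via lithium alkoxide of the C-methylated hydroxy diester 3 (not isolated)
Conditions: LiN(iPr)2 (2.2 equiv), THF, −78 → −30 °C; CH3I, −78 → −40 °C; then Et3SiOTf, −78 → 0 °C
Reagents that add atoms: iodomethane CI; triethylsilyl trifluoromethanesulfonate CC[Si](CC)(CC)OS(=O)(=O)C(F)(F)F
Why: Fráter–Seebach alkylation, in which the alkoxide/ester-enolate dianion is held in a six-membered lithium chelate and iodomethane enters anti to the β-alkoxide, so methyl replaces the former C–H with retention and the quaternary C7 carbinol is set (threo kept) by the purchased neighbouring centre, after which the alkoxide is silylated in the same flask.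

Step 3
Reactants: 4 diethyl (2S,3S)-2-methyl-2,3-bis[(triethylsilyl)oxy]butanedioate
Product: 5 ethyl (2S,3S)-2-methyl-4-oxo-2,3-bis[(triethylsilyl)oxy]butanoate
Conditions: iBu2AlH (1.05 equiv), CH2Cl2, −78 °C; aqueous work-up
Reagents that add atoms: none
Why: Chemoselective iBu2AlH half-reduction, because the ester on the secondary carbon is far less hindered than the one on the quaternary carbon and its α-silyloxy tetrahedral aluminate survives at −78 °C until work-up, giving the aldehyde without touching a stereocentre.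

Step 4
Reactants: 5 ethyl (2S,3S)-2-methyl-4-oxo-2,3-bis[(triethylsilyl)oxy]butanoate
Product: 6 ethyl (2S,3R)-2-methyl-2,3-bis[(triethylsilyl)oxy]pent-4-enoate
Conditions: Ph3PCH3Br, KN(SiMe3)2, THF, 0 °C; then 5, −78 → 0 °C
Reagents that add atoms: methyltriphenylphosphonium bromide C[P+](c1ccccc1)(c1ccccc1)c1ccccc1.[Br-]
Why: Wittig methylenation with the non-stabilised ylide turns the aldehyde into the terminal vinyl group (the later C8a=C1 dienophile) fast enough at low temperature that the α-silyloxy centre does not epimerise (the descriptor changes from S to R only through priority order).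

Step 5
Reactants: 6 ethyl (2S,3R)-2-methyl-2,3-bis[(triethylsilyl)oxy]pent-4-enoate
Product: 7 (2S,3R)-2-methyl-2,3-bis[(triethylsilyl)oxy]pent-4-enal
Conditions: iBu2AlH (1.2 equiv), CH2Cl2, −78 °C; aqueous work-up
Reagents that add atoms: none
Why: iBu2AlH reduction of the remaining hindered α-silyloxy ester stops at the aldehyde because the chelated tetrahedral aluminate is stable at −78 °C, and the quaternary α-carbon cannot epimerise.

Step 6
Reactants: 8 L-isoleucine
Product: 9 (2S,3S)-2-hydroxy-3-methylpentanoic acid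
Conditions: NaNO2, 1 M aq. H2SO4, 0 → 23 °C
Reagents that add atoms: water O
Why: Diazotisation of the α-amino acid, in which the carboxylate displaces N2 to an α-lactone that water reopens, a double inversion that gives the α-hydroxy acid with net retention so both purchased stereocentres are kept.

Step 7
Reactants: 9 (2S,3S)-2-hydroxy-3-methylpentanoic acid
Product: 10 (2S,3S)-2-hydroxy-N-methoxy-N,3-dimethylpentanamide
Conditions: MeNH(OMe)·HCl, DCC, HOBt (cat.), Et3N, CH2Cl2, 0 → 23 °C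
Reagents that add atoms: N,O-dimethylhydroxylamine hydrochloride CNOC.Cl
Why: Carbodiimide amide coupling gives the Weinreb amide under mild conditions that do not epimerise the α-hydroxy centre.

Step 8
Reactants: 10 (2S,3S)-2-hydroxy-N-methoxy-N,3-dimethylpentanamide; 11 3,3-diethoxyprop-1-yne
Product: 12 (5S,6S)-1,1-diethoxy-5-hydroxy-6-methyloct-2-yn-4-one
Conditions: 11 (2.5 equiv), n-BuLi (2.4 equiv), THF, −78 °C; then 10, −78 → −20 °C; H2O
Reagents that add atoms: none
Why: Weinreb ketone synthesis, in which the lithium acetylide (one equivalent only deprotonates the hydroxyl) adds once to give a chelated tetrahedral intermediate that releases the ynone on work-up.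

Step 9
Reactants: 12 (5S,6S)-1,1-diethoxy-5-hydroxy-6-methyloct-2-yn-4-one
Product: 13 (4R,5S,6S)-1,1-diethoxy-4,6-dimethyloct-2-yne-4,5-diol
Conditions: MeMgBr (3 equiv), THF, −78 °C; H2O
Reagents that add atoms: methylmagnesium bromide C[Mg]Br
Why: Cram cyclic-chelate 1,2-addition, in which the magnesium alkoxide and the ketone oxygen form a five-membered chelate and the methyl group attacks the face opposite the sec-butyl group, setting the tertiary carbinol (C3') as R under control of the neighbouring purchased centre.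

Step 10
Reactants: 13 (4R,5S,6S)-1,1-diethoxy-4,6-dimethyloct-2-yne-4,5-diol
Product: 14 (2E,4R,5S,6S)-1,1-diethoxy-4,6-dimethyloct-2-ene-4,5-diol
Conditions: LiAlH4, THF, −20 → 0 °C; aqueous work-up
Reagents that add atoms: none
Why: Alkoxide-directed trans-hydroalumination of the propargylic alcohol followed by protonolysis gives only the E-alkene, and the acetal is inert to hydride at this temperature.

Step 11
Reactants: 14 (2E,4R,5S,6S)-1,1-diethoxy-4,6-dimethyloct-2-ene-4,5-diol
Product: 17 (2E,4R,5S,6S)-4,6-dimethyl-4,5-bis[(triethylsilyl)oxy]oct-2-enal, via bis-silyl ether acetal 15 (not isolated), via lutidinium aminal triflate 16 (not isolated)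
Conditions: Et3SiOTf (4.5 equiv), 2,6-lutidine (6 equiv), CH2Cl2, −78 → 0 °C; then H2O
Reagents that add atoms: triethylsilyl trifluoromethanesulfonate CC[Si](CC)(CC)OS(=O)(=O)C(F)(F)F; water O
Why: Silyl triflate O-silylation protects the secondary and tertiary hydroxyls, and the same Et3SiOTf/2,6-lutidine pair ionises the diethyl acetal to a pyridinium salt that water hydrolyses to the E-enal, with no stereocentre affected.

Step 12
Reactants: 17 (2E,4R,5S,6S)-4,6-dimethyl-4,5-bis[(triethylsilyl)oxy]oct-2-enal; 18 propargyl bromide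
Product: 19 (5E,7R,8S,9S)-7,9-dimethyl-7,8-bis[(triethylsilyl)oxy]undec-5-en-1-yn-4-ol (C4 epimers)
Conditions: Zn dust, THF, 0 → 23 °C; H2O
Reagents that add atoms: none
Why: Barbier propargylation, in which the allenylzinc bromide formed in the flask adds 1,2 to the enal through an SE2' transition state to give the homopropargylic alcohol, whose uncontrolled carbinol centre is oxidised later.

Step 13
Reactants: 19 (5E,7R,8S,9S)-7,9-dimethyl-7,8-bis[(triethylsilyl)oxy]undec-5-en-1-yn-4-ol; 7 (2S,3R)-2-methyl-2,3-bis[(triethylsilyl)oxy]pent-4-enal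
Product: 20 (10E)-4,12,14-trimethyl-3,4,12,13-tetrakis[(triethylsilyl)oxy]hexadeca-1,10-dien-6-yne-5,9-diol (C5/C9 epimers; other centres as in 7 and 19)
Conditions: 19, n-BuLi (2.1 equiv), THF, −78 °C; then 7, −78 °C; H2O at −78 °C
Reagents that add atoms: none
Why: Acetylide 1,2-addition of the alkoxide/acetylide dianion to the non-enolisable aldehyde joins the two fragments (C5–C6 bond), and the cold quench prevents silyl migration to the new alkoxide, whose centre is removed in step 14.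

Step 14
Reactants: 20 (10E)-4,12,14-trimethyl-3,4,12,13-tetrakis[(triethylsilyl)oxy]hexadeca-1,10-dien-6-yne-5,9-diol
Product: 21 (3R,4S,10E,12R,13S,14S)-4,12,14-trimethyl-3,4,12,13-tetrakis[(triethylsilyl)oxy]hexadeca-1,10-dien-6-yne-5,9-dione
Conditions: Dess–Martin periodinane (3 equiv), pyridine, CH2Cl2, 0 °C; crude used at once
Reagents that add atoms: none
Why: Dess–Martin oxidation converts both secondary carbinols into ketones under buffered conditions that spare the silyl ethers and alkenes, erasing the two uncontrolled centres.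

Step 15
Reactants: 21 (3R,4S,10E,12R,13S,14S)-4,12,14-trimethyl-3,4,12,13-tetrakis[(triethylsilyl)oxy]hexadeca-1,10-dien-6-yne-5,9-dione
Product: 23 (7S,8R,8aS)-3-[(1E,3R,4S,5S)-3,5-dimethyl-3,4-bis[(triethylsilyl)oxy]hept-1-en-1-yl]-7-methyl-7,8-bis[(triethylsilyl)oxy]-1,7,8,8a-tetrahydro-6H-isochromen-6-one, via 1,3-diacylallene 22 (not isolated)
Conditions: 1,4-diazabicyclo[2.2.2]octane (0.1 equiv), CHCl3 (5 mM), 23 → 40 °C
Reagents that add atoms: none
Why: Amine-catalysed propargyl-to-allenyl isomerisation gives the 1,3-diacylallene, whose acyl-allene unit reacts as a 1-oxadiene with the tethered vinyl group in an intramolecular inverse-demand hetero-Diels–Alder reaction that forms both rings, and because the allene epimers interconvert (Curtin–Hammett) the half-chair transition state with the C7 methyl equatorial, the trans silyloxy groups axial and the C8–O bond in the inside position of the vinyl group is expected to win, placing H-8a cis to H-8 (8aS) under control of the tartrate-derived C7/C8 pair.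

Step 16
Reactants: 23 (7S,8R,8aS)-3-[(1E,3R,4S,5S)-3,5-dimethyl-3,4-bis[(triethylsilyl)oxy]hept-1-en-1-yl]-7-methyl-7,8-bis[(triethylsilyl)oxy]-1,7,8,8a-tetrahydro-6H-isochromen-6-one
Product: 24 (7S,8R,8aS)-3-[(1E,3R,4S,5S)-3,4-dihydroxy-3,5-dimethylhept-1-en-1-yl]-7,8-dihydroxy-7-methyl-1,7,8,8a-tetrahydro-6H-isochromen-6-one
Conditions: HF·pyridine, pyridine, THF, 0 → 23 °C
Reagents that add atoms: none
Why: Fluoride-mediated desilylation under pyridine-buffered conditions cleaves the four triethylsilyl ethers without ionising the tertiary allylic alcohol or epimerising C8a.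

**Compound list**

1 | diethyl D-tartrate, diethyl (2S,3S)-2,3-dihydroxybutanedioate | CCOC(=O)[C@@H](O)[C@H](O)C(=O)OCC | starting material
2 | diethyl (2S,3S)-2-hydroxy-3-[(triethylsilyl)oxy]butanedioate | CCOC(=O)[C@@H](O[Si](CC)(CC)CC)[C@H](O)C(=O)OCC | intermediate
3 | lithium alkoxide of diethyl (2S,3S)-3-hydroxy-2-methyl-2-[(triethylsilyl)oxy]butanedioate (not isolated) | CCOC(=O)[C@@](C)(O[Si](CC)(CC)CC)[C@H]([O-])C(=O)OCC.[Li+] | intermediate
4 | diethyl (2S,3S)-2-methyl-2,3-bis[(triethylsilyl)oxy]butanedioate | CCOC(=O)[C@@](C)(O[Si](CC)(CC)CC)[C@H](O[Si](CC)(CC)CC)C(=O)OCC | intermediate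
5 | ethyl (2S,3S)-2-methyl-4-oxo-2,3-bis[(triethylsilyl)oxy]butanoate | CCOC(=O)[C@@](C)(O[Si](CC)(CC)CC)[C@H](O[Si](CC)(CC)CC)C=O | intermediate
6 | ethyl (2S,3R)-2-methyl-2,3-bis[(triethylsilyl)oxy]pent-4-enoate | CCOC(=O)[C@@](C)(O[Si](CC)(CC)CC)[C@H](O[Si](CC)(CC)CC)C=C | intermediate
7 | (2S,3R)-2-methyl-2,3-bis[(triethylsilyl)oxy]pent-4-enal | O=C[C@@](C)(O[Si](CC)(CC)CC)[C@H](O[Si](CC)(CC)CC)C=C | intermediate
8 | L-isoleucine, (2S,3S)-2-amino-3-methylpentanoic acid | CC[C@H](C)[C@H](N)C(=O)O | starting material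
9 | (2S,3S)-2-hydroxy-3-methylpentanoic acid | CC[C@H](C)[C@H](O)C(=O)O | intermediate
10 | (2S,3S)-2-hydroxy-N-methoxy-N,3-dimethylpentanamide | CC[C@H](C)[C@H](O)C(=O)N(C)OC | intermediate
11 | 3,3-diethoxyprop-1-yne | C#CC(OCC)OCC | starting material
12 | (5S,6S)-1,1-diethoxy-5-hydroxy-6-methyloct-2-yn-4-one | CC[C@H](C)[C@H](O)C(=O)C#CC(OCC)OCC | intermediate
13 | (4R,5S,6S)-1,1-diethoxy-4,6-dimethyloct-2-yne-4,5-diol | CC[C@H](C)[C@H](O)[C@](C)(O)C#CC(OCC)OCC | intermediate
14 | (2E,4R,5S,6S)-1,1-diethoxy-4,6-dimethyloct-2-ene-4,5-diol | CC[C@H](C)[C@H](O)[C@](C)(O)/C=C/C(OCC)OCC | intermediate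
15 | (2E,4R,5S,6S)-1,1-diethoxy-4,6-dimethyl-4,5-bis[(triethylsilyl)oxy]oct-2-ene (not isolated) | CC[C@H](C)[C@H](O[Si](CC)(CC)CC)[C@](C)(O[Si](CC)(CC)CC)/C=C/C(OCC)OCC | intermediate
16 | 1-[(2E,4R,5S,6S)-1-ethoxy-4,6-dimethyl-4,5-bis[(triethylsilyl)oxy]oct-2-en-1-yl]-2,6-dimethylpyridinium trifluoromethanesulfonate (not isolated; C1 epimers) | CC[C@H](C)[C@H](O[Si](CC)(CC)CC)[C@](C)(O[Si](CC)(CC)CC)/C=C/C(OCC)[n+]1c(C)cccc1C.[O-]S(=O)(=O)C(F)(F)F | intermediate
17 | (2E,4R,5S,6S)-4,6-dimethyl-4,5-bis[(triethylsilyl)oxy]oct-2-enal | CC[C@H](C)[C@H](O[Si](CC)(CC)CC)[C@](C)(O[Si](CC)(CC)CC)/C=C/C=O | intermediate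
18 | propargyl bromide, 3-bromoprop-1-yne | C#CCBr | starting material
19 | (5E,7R,8S,9S)-7,9-dimethyl-7,8-bis[(triethylsilyl)oxy]undec-5-en-1-yn-4-ol (C4 epimers) | CC[C@H](C)[C@H](O[Si](CC)(CC)CC)[C@](C)(O[Si](CC)(CC)CC)/C=C/C(O)CC#C | intermediate
20 | (10E)-4,12,14-trimethyl-3,4,12,13-tetrakis[(triethylsilyl)oxy]hexadeca-1,10-dien-6-yne-5,9-diol (C5/C9 epimers; other centres as in 7 and 19) | CC[C@H](C)[C@H](O[Si](CC)(CC)CC)[C@](C)(O[Si](CC)(CC)CC)/C=C/C(O)CC#CC(O)[C@@](C)(O[Si](CC)(CC)CC)[C@H](O[Si](CC)(CC)CC)C=C | intermediate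
21 | (3R,4S,10E,12R,13S,14S)-4,12,14-trimethyl-3,4,12,13-tetrakis[(triethylsilyl)oxy]hexadeca-1,10-dien-6-yne-5,9-dione | CC[C@H](C)[C@H](O[Si](CC)(CC)CC)[C@](C)(O[Si](CC)(CC)CC)/C=C/C(=O)CC#CC(=O)[C@@](C)(O[Si](CC)(CC)CC)[C@H](O[Si](CC)(CC)CC)C=C | intermediate
22 | (3R,4S,10E,12R,13S,14S)-4,12,14-trimethyl-3,4,12,13-tetrakis[(triethylsilyl)oxy]hexadeca-1,6,7,10-tetraene-5,9-dione (not isolated; both allene epimers) | CC[C@H](C)[C@H](O[Si](CC)(CC)CC)[C@](C)(O[Si](CC)(CC)CC)/C=C/C(=O)C=C=CC(=O)[C@@](C)(O[Si](CC)(CC)CC)[C@H](O[Si](CC)(CC)CC)C=C | intermediate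
23 | (7S,8R,8aS)-3-[(1E,3R,4S,5S)-3,5-dimethyl-3,4-bis[(triethylsilyl)oxy]hept-1-en-1-yl]-7-methyl-7,8-bis[(triethylsilyl)oxy]-1,7,8,8a-tetrahydro-6H-isochromen-6-one | CC[C@H](C)[C@H](O[Si](CC)(CC)CC)[C@](C)(O[Si](CC)(CC)CC)/C=C/C1=CC2=CC(=O)[C@@](C)(O[Si](CC)(CC)CC)[C@H](O[Si](CC)(CC)CC)[C@@H]2CO1 | intermediate
24 | (7S,8R,8aS)-3-[(1E,3R,4S,5S)-3,4-dihydroxy-3,5-dimethylhept-1-en-1-yl]-7,8-dihydroxy-7-methyl-1,7,8,8a-tetrahydro-6H-isochromen-6-one | CC[C@H](C)[C@H](O)[C@](C)(O)/C=C/C1=CC2=CC(=O)[C@@](C)(O)[C@H](O)[C@@H]2CO1 | target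

**Count and risks**

Total step count: 16 (steps 1–5 tartrate fragment, steps 6–12 isoleucine fragment, steps 13–16 after union).
Longest linear sequence: 11 steps (8 → 24, steps 6–16).

Steps most likely to fail:

Step 15. The diacylallene may oligomerise or cyclise otherwise, and the C8a outcome rests on a conformational argument, not on a direct precedent. Fallback, setting out from 7 (with 17 and 18) and coming back at 23: keep C6 at the carbinol level so that the heterodiene is a plain allenyl ketone. Aldehyde 7, propargyl bromide 18 and Zn in THF give 5-methyl-5,6-bis[(triethylsilyl)oxy]oct-7-en-1-yn-4-ol F6. Its dianion (n-BuLi, 2 equiv, −78 °C, cold quench) adds to enal 17 to give 4,12,14-trimethyl-3,4,12,13-tetrakis[(triethylsilyl)oxy]hexadeca-1,10-dien-7-yne-5,9-diol F7. MnO2 in CH2Cl2 oxidises only the allylic and propargylic C9 carbinol to 5-hydroxy-4,12,14-trimethyl-3,4,12,13-tetrakis[(triethylsilyl)oxy]hexadeca-1,10-dien-7-yn-9-one F8. Et3N in warm toluene isomerises this to 5-hydroxy-4,12,14-trimethyl-3,4,12,13-tetrakis[(triethylsilyl)oxy]hexadeca-1,6,7,10-tetraen-9-one F9, which undergoes the same intramolecular hetero-Diels–Alder reaction to 3-[(1E,3R,4S,5S)-3,5-dimethyl-3,4-bis[(triethylsilyl)oxy]hept-1-en-1-yl]-7-methyl-7,8-bis[(triethylsilyl)oxy]-1,7,8,8a-tetrahydro-6H-isochromen-6-ol F10. Dess–Martin oxidation of the allylic C6 carbinol then gives 23.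

Step 2. The α-silyloxy dianion may suffer silyl shifts or give incomplete anti selectivity. Fallback, setting out from 1 and coming back at 4: run the Fráter–Seebach methylation on a benzyl ether and change the protecting groups afterwards. 1 with Bu2SnO (toluene, reflux), then benzyl bromide and CsF, gives diethyl (2S,3S)-2-(benzyloxy)-3-hydroxybutanedioate F1. LiN(iPr)2 (2.2 equiv) and iodomethane give diethyl (2S,3S)-2-(benzyloxy)-3-hydroxy-2-methylbutanedioate F2. Hydrogenolysis (H2, Pd/C, ethanol) gives diethyl (2S,3S)-2,3-dihydroxy-2-methylbutanedioate F3. Et3SiOTf and 2,6-lutidine silylate both hydroxyls to 4.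

Step 3. iBu2AlH may over-reduce or attack the wrong ester. Fallback, setting out from 4 and coming back at 5: differentiate the esters by hydrolysis and reduce a thioester. LiOH (1 equiv, THF/H2O, 0 °C) saponifies only the unhindered ester to (2S,3S)-4-ethoxy-3-methyl-4-oxo-2,3-bis[(triethylsilyl)oxy]butanoic acid F4. Ethanethiol, DCC and 4-(dimethylamino)pyridine give ethyl (2S,3S)-4-(ethylsulfanyl)-2-methyl-4-oxo-2,3-bis[(triethylsilyl)oxy]butanoate F5. Fukuyama reduction (Et3SiH, Pd/C, acetone) gives aldehyde 5.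

**Further compounds**

F1 | step 2 | diethyl (2S,3S)-2-(benzyloxy)-3-hydroxybutanedioate | CCOC(=O)[C@@H](OCc1ccccc1)[C@H](O)C(=O)OCC
F2 | step 2 | diethyl (2S,3S)-2-(benzyloxy)-3-hydroxy-2-methylbutanedioate | CCOC(=O)[C@@](C)(OCc1ccccc1)[C@H](O)C(=O)OCC
F3 | step 2 | diethyl (2S,3S)-2,3-dihydroxy-2-methylbutanedioate | CCOC(=O)[C@@](C)(O)[C@H](O)C(=O)OCC
F4 | step 3 | (2S,3S)-4-ethoxy-3-methyl-4-oxo-2,3-bis[(triethylsilyl)oxy]butanoic acid | CCOC(=O)[C@@](C)(O[Si](CC)(CC)CC)[C@H](O[Si](CC)(CC)CC)C(=O)O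
F5 | step 3 | ethyl (2S,3S)-4-(ethylsulfanyl)-2-methyl-4-oxo-2,3-bis[(triethylsilyl)oxy]butanoate | CCOC(=O)[C@@](C)(O[Si](CC)(CC)CC)[C@H](O[Si](CC)(CC)CC)C(=O)SCC
F6 | step 15 | 5-methyl-5,6-bis[(triethylsilyl)oxy]oct-7-en-1-yn-4-ol (centres of 7 kept; C4 epimers) | C#CCC(O)[C@@](C)(O[Si](CC)(CC)CC)[C@H](O[Si](CC)(CC)CC)C=C
F7 | step 15 | 4,12,14-trimethyl-3,4,12,13-tetrakis[(triethylsilyl)oxy]hexadeca-1,10-dien-7-yne-5,9-diol (10E; C5/C9 epimers) | CC[C@H](C)[C@H](O[Si](CC)(CC)CC)[C@](C)(O[Si](CC)(CC)CC)/C=C/C(O)C#CCC(O)[C@@](C)(O[Si](CC)(CC)CC)[C@H](O[Si](CC)(CC)CC)C=C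
F8 | step 15 | 5-hydroxy-4,12,14-trimethyl-3,4,12,13-tetrakis[(triethylsilyl)oxy]hexadeca-1,10-dien-7-yn-9-one (10E; C5 epimers) | CC[C@H](C)[C@H](O[Si](CC)(CC)CC)[C@](C)(O[Si](CC)(CC)CC)/C=C/C(=O)C#CCC(O)[C@@](C)(O[Si](CC)(CC)CC)[C@H](O[Si](CC)(CC)CC)C=C
F9 | step 15 | 5-hydroxy-4,12,14-trimethyl-3,4,12,13-tetrakis[(triethylsilyl)oxy]hexadeca-1,6,7,10-tetraen-9-one (10E; C5 and allene epimers) | CC[C@H](C)[C@H](O[Si](CC)(CC)CC)[C@](C)(O[Si](CC)(CC)CC)/C=C/C(=O)C=C=CC(O)[C@@](C)(O[Si](CC)(CC)CC)[C@H](O[Si](CC)(CC)CC)C=C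
F10 | step 15 | 3-[(1E,3R,4S,5S)-3,5-dimethyl-3,4-bis[(triethylsilyl)oxy]hept-1-en-1-yl]-7-methyl-7,8-bis[(triethylsilyl)oxy]-1,7,8,8a-tetrahydro-6H-isochromen-6-ol (C6 epimers; C7, C8, C8a as in 23) | CC[C@H](C)[C@H](O[Si](CC)(CC)CC)[C@](C)(O[Si](CC)(CC)CC)/C=C/C1=CC2=CC(O)[C@@](C)(O[Si](CC)(CC)CC)[C@H](O[Si](CC)(CC)CC)[C@@H]2CO1
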